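**Retrosynthetic overview**
- Target ⇒ tri-O-benzyl (E)-enone: one final hydrogenation saturates C2=C3 and removes the three benzyl ethers.
- Enone ⇒ β-hydroxy ketone (dehydration) ⇒ key C2–C3 bond: intermolecular aldol addition of the lithium enolate of 2,4,6-tris(benzyloxy)acetophenone to 9-phenylnonanal.
- 9-Phenylnonanal ⇒ 9-phenylnonan-1-ol ⇒ methyl 9-phenylnonanoate ⇒ methyl 9-oxo-9-phenylnonanoate ⇒ benzene + monomethyl azelate acid chloride (Friedel–Crafts).
- Tribenzyl ketone ⇒ 2,4,6-trihydroxyacetophenone + benzyl bromide.
- No ring is formed: the phenyl ring comes from benzene and the phloroglucinol ring from phloroacetophenone.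

Assumption: the target SMILES has no stereocentre (the compound is achiral), so no enantiocontrol is needed; the carbinol centres that appear in three intermediates are racemic and are removed again.

**Step 1**
Reactants: 1 9-methoxy-9-oxononanoic acid (monomethyl azelate)
Product: 2 methyl 9-chloro-9-oxononanoate
Conditions: (COCl)2 (1.3 equiv), DMF (cat.), CH2Cl2, 0 °C to rt, 2 h; evaporate
Reagents that add atoms: oxalyl chloride, ClC(=O)C(=O)Cl
Why: Acid chloride formation through the DMF-derived chloroiminium catalyst is essentially quantitative for a simple aliphatic acid and leaves the methyl ester untouched.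

**Step 2**
Reactants: 2 methyl 9-chloro-9-oxononanoate; 3 benzene
Product: 4 methyl 9-oxo-9-phenylnonanoate
Conditions: AlCl3 (2.3 equiv), benzene (solvent), 0 °C to rt, 3 h; ice/aq. HCl
Reagents that add atoms: none
Why: Friedel–Crafts acylation of benzene by the acylium ion stops at the mono-ketone because the product ring is deactivated, and the ester only ties up one extra equivalent of AlCl3.

**Step 3**
Reactants: 4 methyl 9-oxo-9-phenylnonanoate
Product: 6 methyl 9-phenylnonanoate, via methyl 9-hydroxy-9-phenylnonanoate 5 (not isolated)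
Conditions: Et3SiH (3 equiv), CF3CO2H, rt to 50 °C, 16 h
Reagents that add atoms: none
Why: Ionic hydrogenation (silane/trifluoroacetic acid deoxygenation) reduces the protonated aryl ketone to the racemic benzylic alcohol 5, which ionises to the benzylic cation and takes a second hydride to give CH2, while the aliphatic ester is inert.

**Step 4**
Reactants: 6 methyl 9-phenylnonanoate
Product: 7 9-phenylnonan-1-ol
Conditions: LiAlH4 (1.0 equiv), THF, 0 °C to rt, 2 h; Na2SO4·10H2O quench
Reagents that add atoms: none
Why: Hydride reduction of an unhindered methyl ester to the primary alcohol with LiAlH4 is general, and nothing else in the molecule is reducible.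

**Step 5**
Reactants: 7 9-phenylnonan-1-ol
Product: 8 9-phenylnonanal
Conditions: TEMPO (0.1 equiv), PhI(OAc)2 (1.1 equiv), CH2Cl2, rt, 3 h
Reagents that add atoms: none
Why: Oxoammonium-mediated (TEMPO/PhI(OAc)2) oxidation of a primary alcohol stops at the aldehyde under anhydrous conditions without over-oxidation to the acid.

**Step 6**
Reactants: 9 1-(2,4,6-trihydroxyphenyl)ethan-1-one (phloroacetophenone)
Product: 10 1-[2,4,6-tris(benzyloxy)phenyl]ethan-1-one
Conditions: BnBr (3.6 equiv), K2CO3 (5 equiv), DMF, 80 °C, 8 h
Reagents that add atoms: benzyl bromide, BrCc1ccccc1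
Why: Williamson ether synthesis, in which the acyl group lowers the ring-carbon nucleophilicity of the phenoxides so O-benzylation dominates, and heating in DMF also alkylates the two hydrogen-bonded ortho hydroxyls.

**Step 7**
Reactants: 10 1-[2,4,6-tris(benzyloxy)phenyl]ethan-1-one; 8 9-phenylnonanal
Product: 12 3-hydroxy-11-phenyl-1-[2,4,6-tris(benzyloxy)phenyl]undecan-1-one, via lithium 1-[2,4,6-tris(benzyloxy)phenyl]ethen-1-olate 11 (not isolated)
Conditions: LiN(iPr)2 (LDA, commercial solution, 1.1 equiv), THF, −78 °C, 45 min; then 8 (1.1 equiv), −78 °C, 1 h; AcOH, −78 °C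
Reagents that add atoms: lithium diisopropylamide, [Li]N(C(C)C)C(C)C
Why: Directed intermolecular aldol addition, in which the methyl ketone is completely and irreversibly enolised before the enolisable aldehyde is added so only the cross C2–C3 bond forms, the new carbinol centre arises as a racemate (uncontrolled, removed in step 8), and the lithium sits only in 11 and is lost on the cold acid quench.

**Step 8**
Reactants: 12 3-hydroxy-11-phenyl-1-[2,4,6-tris(benzyloxy)phenyl]undecan-1-one
Product: 14 (E)-11-phenyl-1-[2,4,6-tris(benzyloxy)phenyl]undec-2-en-1-one, via 3-mesyloxy ketone 13 (not isolated)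
Conditions: MsCl (1.5 equiv), Et3N (4 equiv), CH2Cl2, 0 °C to rt, 12 h
Reagents that add atoms: methanesulfonyl chloride, CS(=O)(=O)Cl
Why: Mesylation followed by E1cB elimination of the β-mesyloxy ketone gives the conjugated, thermodynamically favoured (E)-enone and erases the carbinol stereocentre, the mesyl group being carried only by 13.

**Step 9**
Reactants: 14 (E)-11-phenyl-1-[2,4,6-tris(benzyloxy)phenyl]undec-2-en-1-one
Product: 16 11-phenyl-1-(2,4,6-trihydroxyphenyl)undecan-1-one, via 11-phenyl-1-[2,4,6-tris(benzyloxy)phenyl]undecan-1-one 15 (not isolated)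
Conditions: H2 (1 atm), 10% Pd/C, EtOAc/MeOH (1:1), rt, 12 h
Reagents that add atoms: none
Why: Catalytic hydrogenation saturates the enone C=C first, and the same Pd/C then hydrogenolyses the three aryl benzyl ethers to give the target, while the hydrogen-bonded trihydroxyaryl ketone and the isolated phenyl ring are not reduced at 1 atm and rt.

**Compound list**
1 | 9-methoxy-9-oxononanoic acid (monomethyl azelate) | COC(=O)CCCCCCCC(=O)O | starting material
2 | methyl 9-chloro-9-oxononanoate | COC(=O)CCCCCCCC(=O)Cl | intermediate
3 | benzene | c1ccccc1 | starting material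
4 | methyl 9-oxo-9-phenylnonanoate | COC(=O)CCCCCCCC(=O)c1ccccc1 | intermediate
5 | methyl 9-hydroxy-9-phenylnonanoate (racemic, not isolated) | COC(=O)CCCCCCCC(O)c1ccccc1 | intermediate
6 | methyl 9-phenylnonanoate | COC(=O)CCCCCCCCc1ccccc1 | intermediate
7 | 9-phenylnonan-1-ol | OCCCCCCCCCc1ccccc1 | intermediate
8 | 9-phenylnonanal | O=CCCCCCCCCc1ccccc1 | intermediate
9 | 1-(2,4,6-trihydroxyphenyl)ethan-1-one (phloroacetophenone) | CC(=O)c1c(O)cc(O)cc1O | starting material
10 | 1-[2,4,6-tris(benzyloxy)phenyl]ethan-1-one | CC(=O)c1c(OCc2ccccc2)cc(OCc2ccccc2)cc1OCc1ccccc1 | intermediate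
11 | lithium 1-[2,4,6-tris(benzyloxy)phenyl]ethen-1-olate (not isolated) | [Li]OC(=C)c1c(OCc2ccccc2)cc(OCc2ccccc2)cc1OCc1ccccc1 | intermediate
12 | 3-hydroxy-11-phenyl-1-[2,4,6-tris(benzyloxy)phenyl]undecan-1-one (racemic) | O=C(CC(O)CCCCCCCCc1ccccc1)c1c(OCc2ccccc2)cc(OCc2ccccc2)cc1OCc1ccccc1 | intermediate
13 | 1-oxo-11-phenyl-1-[2,4,6-tris(benzyloxy)phenyl]undecan-3-yl methanesulfonate (racemic, not isolated) | CS(=O)(=O)OC(CC(=O)c1c(OCc2ccccc2)cc(OCc2ccccc2)cc1OCc1ccccc1)CCCCCCCCc1ccccc1 | intermediate
14 | (E)-11-phenyl-1-[2,4,6-tris(benzyloxy)phenyl]undec-2-en-1-one | O=C(/C=C/CCCCCCCCc1ccccc1)c1c(OCc2ccccc2)cc(OCc2ccccc2)cc1OCc1ccccc1 | intermediate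
15 | 11-phenyl-1-[2,4,6-tris(benzyloxy)phenyl]undecan-1-one (not isolated) | O=C(CCCCCCCCCCc1ccccc1)c1c(OCc2ccccc2)cc(OCc2ccccc2)cc1OCc1ccccc1 | intermediate
16 | 11-phenyl-1-(2,4,6-trihydroxyphenyl)undecan-1-one (achiral) | O=C(CCCCCCCCCCc1ccccc1)c1c(O)cc(O)cc1O | target

**Step count**
Total steps: 9. Longest linear sequence: 8 steps (steps 1, 2, 3, 4, 5, 7, 8, 9 from monomethyl azelate 1); step 6 is the one-step side branch that joins at step 7.

**Three steps most likely to fail, with fallbacks**

Step 7 (aldol addition). The enolate is flanked by two ortho benzyloxy groups and the aldehyde is enolisable, so proton exchange, aldehyde self-condensation or retro-aldol on warming can lower the yield. The fallback sets out from ketone 10. It is converted with Me3SiOTf/Et3N (CH2Cl2, 0 °C) into the silyl enol ether trimethyl({1-[2,4,6-tris(benzyloxy)phenyl]ethenyl}oxy)silane F1. F1 is then added to aldehyde 8 in a Mukaiyama aldol reaction (BF3·OEt2, CH2Cl2, −78 °C). This neutral, Lewis-acid-driven addition avoids any basic enolate/aldehyde equilibration. The silyl group leaves as fluorotrimethylsilane, and aqueous work-up gives aldol 12, where the route is rejoined.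

Step 6 (tribenzylation). Phloroglucinol-type phenoxides can be benzylated on ring carbon, and the two chelated ortho hydroxyls react slowly, so mixtures are possible. The fallback sets out from 9. Only the 2- and 4-hydroxyls are benzylated under mild conditions (BnBr 2.1 equiv, K2CO3, acetone, reflux), which leaves the last, chelated hydroxyl free and gives 1-[2,4-bis(benzyloxy)-6-hydroxyphenyl]ethan-1-one F2. The remaining hydrogen-bonded phenol is then etherified under Mitsunobu conditions (benzyl alcohol, PPh3, diisopropyl azodicarboxylate, THF, 0 °C to rt), where no free polyphenoxide is present. This comes back to the route at 10.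

Step 9 (global hydrogenation). Hydrogenolysis of the two hindered ortho benzyl ethers may stall, or prolonged exposure may start to reduce the aryl ketone. The fallback sets out from 14. Only the C=C bond is hydrogenated with RhCl(PPh3)3 (5 mol %), H2 (1 atm), benzene/EtOH, rt, and 15 (already in the compound list) is isolated. The three benzyl ethers are then cleaved without hydrogen by BCl3 (6 equiv) with pentamethylbenzene as benzyl-cation scavenger in CH2Cl2 at −78 °C. This comes back to the route at 16. Compounds outside the compound list on this path: none F0.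

**Further compounds**
F1 | step 7 | trimethyl({1-[2,4,6-tris(benzyloxy)phenyl]ethenyl}oxy)silane | C=C(O[Si](C)(C)C)c1c(OCc2ccccc2)cc(OCc2ccccc2)cc1OCc1ccccc1
F2 | step 6 | 1-[2,4-bis(benzyloxy)-6-hydroxyphenyl]ethan-1-one | CC(=O)c1c(O)cc(OCc2ccccc2)cc1OCc1ccccc1
F0 | step 9 | none | none
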